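The γ‑lactone ring (C13, C14, C15, O, C16) is read as an oxidised 3‑substituted furan whose β‑carbon is the spiro atom C13, held 1,4 to the C9 oxygen. The oxolane ring O–C9–C11–C12–C13 is therefore closed last, by a bromenium‑triggered dearomative ipso‑spiroetherification. In one operation this sets the C13–O bond, the quaternary stereocentre C13 and the acetal oxidation level at C16. The precursor is a 9α‑hydroxy 3‑furylethyl decalin that already carries the 19,20‑lactone. It is reached from commercial (+)‑marrubiin by moving the lactone from O6 to C20 through a Barton nitrite C–H oxidation. Enol‑ether hydrogenation and acetal oxidation complete the target.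

Key step: step 6

Assumption: labdane numbering is used (decalin C1–C10, C17 on C8, C18 and C19 on C4, C20 on C10, side chain C11–C16); the target is read as (4S,5R,6R,8R,9R,10S,13S), and (+)‑marrubiin, a purchasable furanolabdane with the same six decalin stereocentres, is taken as the commercial starting material.

Step 1
Reactants: 1 (+)‑marrubiin (15,16‑epoxy‑9α‑hydroxylabda‑13(16),14‑dien‑19,6β‑olide; C17 methyl α)
Product: 3 methyl marrubiinate (methyl 15,16‑epoxy‑6β,9α‑dihydroxylabda‑13(16),14‑dien‑19‑oate), via potassium marrubiinate 2 (not isolated)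
Conditions: KOH (1.05 equiv), MeOH/H2O, 70 °C; evaporate; then MeI, DMF, 0 °C to rt
Reagents that add atoms: potassium hydroxide [K+].[OH-]; iodomethane CI
Why: Saponification opens the 19,6β‑γ‑lactone and SN2 O‑methylation of the carboxylate traps the hydroxy acid as its methyl ester before it can relactonise, with all stereocentres untouched.

Step 2
Reactants: 3 methyl marrubiinate
Product: 4 methyl 15,16‑epoxy‑9α‑hydroxy‑6β‑(nitrosooxy)labda‑13(16),14‑dien‑19‑oate (6β‑nitrite ester)
Conditions: NOCl (1.1 equiv), pyridine, −20 °C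
Reagents that add atoms: nitrosyl chloride O=NCl
Why: Nitrite ester formation (O‑nitrosation) at the secondary 6β‑hydroxyl; the tertiary 9α‑hydroxyl, flanked by C8 and the quaternary C10, is expected to stay free with one equivalent of NOCl in cold pyridine, and the furan should not be attacked under these conditions.

Step 3
Reactants: 4 6β‑nitrite ester
Product: 6 methyl (E)‑15,16‑epoxy‑6β,9α‑dihydroxy‑20‑(hydroxyimino)labda‑13(16),14‑dien‑19‑oate, via 20‑nitroso ester 5 (not isolated)
Conditions: hν (Hg lamp, Pyrex), benzene, 10 °C, Ar; then i‑PrOH, 60 °C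
Reagents that add atoms: none
Why: Barton nitrite photolysis: O–NO homolysis gives the 6β‑alkoxyl radical, which abstracts hydrogen from the 1,3‑diaxial C20 methyl group through a six‑membered transition state (1,5‑hydrogen transfer; C19 carries no hydrogen), the C20 radical recombines with NO and the nitroso compound tautomerises to the oxime on warming, with no stereocentre changed.

Step 4
Reactants: 6 20‑oxime
Product: 7 methyl 6β,20:15,16‑diepoxy‑9α,20‑dihydroxylabda‑13(16),14‑dien‑19‑oate (6β,20‑hemiacetal, C20 epimers)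
Conditions: TiCl3 (aq.), NH4OAc, THF/H2O, 0 °C to rt
Reagents that add atoms: water O
Why: Reductive deoximation: TiCl3 cleaves the N–O bond, the imine is hydrolysed to the C20 aldehyde and the 6β‑hydroxyl traps it at once as the five‑membered hemiacetal, under buffered conditions that should spare the furan and the ester.

Step 5
Reactants: 7 6β,20‑hemiacetal
Product: 9 15,16‑epoxy‑6β,9α‑dihydroxylabda‑13(16),14‑dien‑19,20‑olide, via triol ester 8 (not isolated)
Conditions: NaBH4, MeOH, −20 to 0 °C; then AcOH (cold quench)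
Reagents that add atoms: none
Why: Borohydride reduction of the open hydroxy‑aldehyde form gives the primary C20 alkoxide, which lies 1,3‑diaxial to the C19 ester and should close the strain‑free bridged δ‑lactone by intramolecular transesterification faster than the hindered secondary 6β‑hydroxyl can form the γ‑lactone, and the cold acidic quench stops base‑mediated translactonisation.

Step 6
Reactants: 9 15,16‑epoxy‑6β,9α‑dihydroxylabda‑13(16),14‑dien‑19,20‑olide
Product: 11 (13S)‑9α,13:15,16‑diepoxy‑6β‑hydroxy‑16‑methoxylabd‑14‑en‑19,20‑olide (C16 epimers), via 16‑bromo spiro ether 10 (not isolated)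
Conditions: NBS (1.0 equiv), (DHQD)2PHAL or (DHQ)2PHAL (hydroquinidine or hydroquinine 1,4‑phthalazinediyl diether, 10 mol%, the pseudo‑enantiomer that furnishes 11), CHCl3/hexane, −60 °C; then MeOH, 2,6‑lutidine, −60 to 0 °C
Reagents that add atoms: methanol CO
Why: Proposed new method: the catalyst‑bound bromenium ion is expected to add to the furan at C16, the α‑position next to the alkyl branch, which gives a 2H‑furanium ion with its charge on C13 and C15; the axial 9α‑hydroxyl, held by the C11–C12 tether, captures C13 ipso, and the α‑bromo ether 10 is then methanolysed through its oxocarbenium ion to the acetal 11. The closest known reaction types are the alkoxybromination of furans (Clauson–Kaas type), the NBS‑induced spiroetherification of furyl alkanols and the cinchona‑alkaloid‑catalysed dearomative halocyclisation of benzofurans and indoles, and the C13–O bond formation is the microscopic reverse of the acid‑induced aromatisation by which 9,13‑epoxy enol ethers of this family open to 9‑hydroxy furans. The oxolane ring, the only ring formed, closes in a polar 5‑exo‑trig C–O closure onto the furanium ion. C9 keeps its configuration because only its O–H bond reacts; C13 is new, and since C1H2 and the C17 methyl group flank the tether almost symmetrically the substrate gives little bias, so the face is to be set by the halenium‑transfer catalyst (reagent control); C16 forms as an epimer mixture that is erased in step 8. The step needs regioselectivity for bromination at C16 with ipso closure over bromination at C15 with six‑membered closure at C16, which the cation‑stabilising alkyl group on C13 and the short tether should secure, and chemoselectivity for the furan over the enol ether of the product, which one equivalent of NBS at low temperature should secure.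

Step 7
Reactants: 11 (13S)‑16‑methoxy spiro enol ether
Product: 12 (13S)‑9α,13:15,16‑diepoxy‑6β‑hydroxy‑16‑methoxylabdan‑19,20‑olide (C16 epimers)
Conditions: H2 (1 atm), 5% Rh on Al2O3, EtOAc, Et3N (trace), rt
Reagents that add atoms: none
Why: Catalytic hydrogenation of the electron‑rich enol ether C14=C15; rhodium on alumina buffered with Et3N is chosen so that the allylic C13–O9 bond is not hydrogenolysed and the acid‑labile allylic acetal is not ionised, and no new stereocentre arises.

Step 8
Reactants: 12 (13S)‑16‑methoxy oxolane acetal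
Product: 13 (13S)‑9α,13‑epoxy‑6β‑hydroxy‑8βH‑labdane‑19,20:16,15‑diolide (target)
Conditions: mCPBA, BF3·OEt2 (0.3 equiv), CH2Cl2, −20 to 0 °C
Reagents that add atoms: 3‑chloroperoxybenzoic acid OOC(=O)c1cccc(Cl)c1
Why: Peracid oxidation of a cyclic acetal to the lactone: BF3 ionises the methyl acetal to the C16 oxocarbenium ion, the peracid adds and the peroxy acetal collapses with loss of 3‑chlorobenzoic acid to the γ‑lactone, which erases the C16 stereocentre and should tolerate the free 6β‑hydroxyl, the oxolane and the δ‑lactone.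

Compound list
1 | (+)‑marrubiin (15,16‑epoxy‑9α‑hydroxylabda‑13(16),14‑dien‑19,6β‑olide; C17 methyl α) | C[C@@H]1C[C@@H](O3)[C@@H]2[C@](C)(CCC[C@]2(C)C3=O)[C@@]1(O)CCc1ccoc1 | starting material
2 | potassium marrubiinate (potassium 15,16‑epoxy‑6β,9α‑dihydroxylabda‑13(16),14‑dien‑19‑oate) | C[C@@H]1C[C@@H](O)[C@@H]2[C@](C)(CCC[C@]2(C)C(=O)[O-])[C@@]1(O)CCc1ccoc1.[K+] | intermediate
3 | methyl marrubiinate (methyl 15,16‑epoxy‑6β,9α‑dihydroxylabda‑13(16),14‑dien‑19‑oate) | C[C@@H]1C[C@@H](O)[C@@H]2[C@](C)(CCC[C@]2(C)C(=O)OC)[C@@]1(O)CCc1ccoc1 | intermediate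
4 | methyl 15,16‑epoxy‑9α‑hydroxy‑6β‑(nitrosooxy)labda‑13(16),14‑dien‑19‑oate | C[C@@H]1C[C@@H](ON=O)[C@@H]2[C@](C)(CCC[C@]2(C)C(=O)OC)[C@@]1(O)CCc1ccoc1 | intermediate
5 | methyl 15,16‑epoxy‑6β,9α‑dihydroxy‑20‑nitrosolabda‑13(16),14‑dien‑19‑oate | C[C@@H]1C[C@@H](O)[C@@H]2[C@](CN=O)(CCC[C@]2(C)C(=O)OC)[C@@]1(O)CCc1ccoc1 | intermediate
6 | methyl (E)‑15,16‑epoxy‑6β,9α‑dihydroxy‑20‑(hydroxyimino)labda‑13(16),14‑dien‑19‑oate | C[C@@H]1C[C@@H](O)[C@@H]2[C@](/C=N/O)(CCC[C@]2(C)C(=O)OC)[C@@]1(O)CCc1ccoc1 | intermediate
7 | methyl 6β,20:15,16‑diepoxy‑9α,20‑dihydroxylabda‑13(16),14‑dien‑19‑oate (C20 epimers) | C[C@@H]1C[C@@H](O3)[C@@H]2[C@](C3O)(CCC[C@]2(C)C(=O)OC)[C@@]1(O)CCc1ccoc1 | intermediate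
8 | methyl 15,16‑epoxy‑6β,9α,20‑trihydroxylabda‑13(16),14‑dien‑19‑oate | C[C@@H]1C[C@@H](O)[C@@H]2[C@](CO)(CCC[C@]2(C)C(=O)OC)[C@@]1(O)CCc1ccoc1 | intermediate
9 | 15,16‑epoxy‑6β,9α‑dihydroxylabda‑13(16),14‑dien‑19,20‑olide | C[C@@H]1C[C@@H](O)[C@@H]2[C@]3(CCC[C@]2(C)C(=O)OC3)[C@@]1(O)CCc1ccoc1 | intermediate
10 | (13S)‑16‑bromo‑9α,13:15,16‑diepoxy‑6β‑hydroxylabd‑14‑en‑19,20‑olide (C16 epimers) | C[C@@H]1C[C@@H](O)[C@@H]2[C@]3(CCC[C@]2(C)C(=O)OC3)[C@@]12CC[C@@]1(C=COC1Br)O2 | intermediate
11 | (13S)‑9α,13:15,16‑diepoxy‑6β‑hydroxy‑16‑methoxylabd‑14‑en‑19,20‑olide (C16 epimers) | C[C@@H]1C[C@@H](O)[C@@H]2[C@]3(CCC[C@]2(C)C(=O)OC3)[C@@]12CC[C@@]1(C=COC1OC)O2 | intermediate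
12 | (13S)‑9α,13:15,16‑diepoxy‑6β‑hydroxy‑16‑methoxylabdan‑19,20‑olide (C16 epimers) | C[C@@H]1C[C@@H](O)[C@@H]2[C@]3(CCC[C@]2(C)C(=O)OC3)[C@@]12CC[C@@]1(CCOC1OC)O2 | intermediate
13 | (13S)‑9α,13‑epoxy‑6β‑hydroxy‑8βH‑labdane‑19,20:16,15‑diolide | C[C@@H]1C[C@@H](O)[C@@H]2[C@]3(CCC[C@]2(C)C(=O)OC3)[C@@]12CC[C@@]1(CCOC1=O)O2 | target

Total step count: 8
Longest linear sequence: 8 steps (1 to 13)

Steps most likely to fail

1. Step 6 (Proposed new method). Facial control at C13 may be weak, because the substrate is nearly unbiased and catalyst control on a furan is unproven. The bromenium ion may also enter at C15 and lead to six‑membered closure at C16, and the enol ether may be brominated further once it has formed. The fallback uses known chemistry, sets out from 9 and comes back at 11. Clauson–Kaas alkoxybromination of 9 (NBS, NaHCO3, MeOH, −40 °C) should give 15,16‑epoxy‑6β,9α‑dihydroxy‑15,16‑dimethoxylabd‑13‑en‑19,20‑olide F1 as a mixture of acetal epimers. Pyridinium p‑toluenesulfonate in CH2Cl2 over 4 Å molecular sieves then ionises the acetals reversibly. Closure at C16 to a six‑membered acetal can revert, whereas addition of the 9α‑hydroxyl to C13 of the vinylogous C15 oxocarbenium ion with loss of methanol drains the mixture to 11 and its C13 epimer. Without catalyst control the two epimers are separated by chromatography on base‑washed silica, and the route continues from 11.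

2. Step 3. The 6β‑alkoxyl radical may fragment (β‑scission of C5–C6 or C6–C7) instead of transferring hydrogen, and a trace of 9α‑nitrite or of nitrosated furan from step 2 may decompose on irradiation. The fallback sets out from 3 and comes back at 9. Dehydrogenative silylation of 3 (Et2SiH2, [Ir(cod)OMe]2 cat., THF, rt) should give methyl 6β‑(diethylsilyloxy)‑15,16‑epoxy‑9α‑hydroxylabda‑13(16),14‑dien‑19‑oate F2. Rhodium‑catalysed hydroxyl‑directed δ‑C–H silylation ([Rh(cod)Cl]2, Xantphos, norbornene, THF, 100 °C) should close the 6β‑O–SiEt2–C20 oxasilinane F3 on the 1,3‑diaxial methyl group. Tamao–Fleming oxidation (H2O2, KHCO3, KF, THF/MeOH) then gives triol ester 8, which is lactonised with catalytic K2CO3 in MeOH at 0 °C to 9.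

3. Step 5. Lactonisation may occur through the 6β‑hydroxyl, or the product may translactonise under base to the 19,6β‑olide, because both hydroxyls are 1,3‑diaxial to the ester. The fallback sets out from 6 and comes back at 9. Dess–Martin periodinane (3 equiv, wet CH2Cl2, NaHCO3) should oxidise the 6β‑alcohol and cleave the aldoxime oxidatively to methyl 15,16‑epoxy‑9α‑hydroxy‑6,20‑dioxolabda‑13(16),14‑dien‑19‑oate F4. NaBH4 (THF/MeOH, −40 °C) then reduces the aldehyde first, so the C20 alkoxide lactonises while C6 is still a ketone. On warming to 0 °C the hindered 6‑ketone should be reduced from the open α‑face to the axial 6β‑alcohol. The lactone regiochemistry is thus fixed by the order of events, and 9 is reached after a cold AcOH quench.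

Further compounds
F1 | step 6 | 15,16‑epoxy‑6β,9α‑dihydroxy‑15,16‑dimethoxylabd‑13‑en‑19,20‑olide (acetal epimers) | C[C@@H]1C[C@@H](O)[C@@H]2[C@]3(CCC[C@]2(C)C(=O)OC3)[C@@]1(O)CCC1=CC(OC)OC1OC
F2 | step 3 | methyl 6β‑(diethylsilyloxy)‑15,16‑epoxy‑9α‑hydroxylabda‑13(16),14‑dien‑19‑oate | C[C@@H]1C[C@@H](O[SiH](CC)CC)[C@@H]2[C@](C)(CCC[C@]2(C)C(=O)OC)[C@@]1(O)CCc1ccoc1
F3 | step 3 | methyl 6β,20‑(diethylsilanediyloxy)‑15,16‑epoxy‑9α‑hydroxylabda‑13(16),14‑dien‑19‑oate (O6–Si–C20 oxasilinane) | C[C@@H]1C[C@@H](O3)[C@@H]2[C@](C[Si]3(CC)CC)(CCC[C@]2(C)C(=O)OC)[C@@]1(O)CCc1ccoc1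
F4 | step 5 | methyl 15,16‑epoxy‑9α‑hydroxy‑6,20‑dioxolabda‑13(16),14‑dien‑19‑oate | C[C@@H]1CC(=O)[C@@H]2[C@](C=O)(CCC[C@]2(C)C(=O)OC)[C@@]1(O)CCc1ccoc1
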